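**Plan**
- Retrosynthetic cuts (germacrane numbering): the C9 acetate; the ring bond C9–C10; the lactone unit at C11–C7, C11=C13 and C12–O6; C4=C5; C1=C10; the C6–C7 epoxide back to an (E)-allylic alcohol.
- Enabling feature: O9 is 1,3 to C7 and O6 is vicinal to C7. With C6–C7 as a trans-epoxide, an O9-bound phosphonoacetate reaches C7 through a six-membered ring, and the freed O6 alkoxide then sits 1,4 to the acyl carbon.
- Forward order: a linear epoxy-diene vinyl iodide is assembled; the C11–C7 bond closes a δ-lactone (oxan-2-one), which contracts to the γ-lactone (oxolan-2-one) of the target by O9→O6 acyl transfer; Horner–Wadsworth–Emmons reaction with formaldehyde adds the methylene.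
- The ten-membered carbocycle is then closed at C9–C10 by a Nozaki–Hiyama–Kishi reaction; oxidation and reduction at C9 and acetylation finish the route.
- Stereochemistry: C6 and C7 come from a Sharpless epoxidation; inversion at C7 in the key step turns the trans-epoxide into the cis-fused lactone; C9 comes from a CBS reduction of the enone (both C9 epimers converge); C4=C5 from Still–Gennari and C1=C10 from Stork–Zhao olefination.

Key step: step 14

Remark: germacrane numbering is used only as a labelling aid (lactone O on C6, C7–C11 bond, acetoxy on C9, acyloxymethyl C15 on C4); the target is read as the cis-fused (6R,7R,9S) lactone with 1(10)Z and 4Z (C15 cis to C6) double bonds.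

**Route**

Step 1
Reactants: 1 3-[(tert-butyldimethylsilyl)oxy]propanal; 2 ethyl (triphenylphosphoranylidene)acetate
Product: 3 ethyl (E)-5-[(tert-butyldimethylsilyl)oxy]pent-2-enoate
Conditions: CH2Cl2, rt
Reagents that add atoms: none
Why: Wittig olefination with a stabilised ylide should give the (E)-enoate from an unhindered aldehyde.

Step 2
Reactants: 3 ethyl (E)-5-[(tert-butyldimethylsilyl)oxy]pent-2-enoate
Product: 4 (E)-5-[(tert-butyldimethylsilyl)oxy]pent-2-en-1-ol
Conditions: DIBAL-H (2.2 equiv), CH2Cl2, −78 °C; Rochelle salt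
Reagents that add atoms: none
Why: DIBAL-H 1,2-reduction of a conjugated ester should give the allylic alcohol and leave the silyl ether intact.

Step 3
Reactants: 4 (E)-5-[(tert-butyldimethylsilyl)oxy]pent-2-en-1-ol
Product: 5 [(2R,3R)-3-{2-[(tert-butyldimethylsilyl)oxy]ethyl}oxiran-2-yl]methanol
Conditions: Ti(OiPr)4 (cat.), D-(−)-diethyl tartrate (cat.), t-BuOOH, 4 Å MS, CH2Cl2, −20 °C
Reagents that add atoms: tert-butyl hydroperoxide, CC(C)(C)OO
Why: Sharpless asymmetric epoxidation of an (E)-allylic alcohol with the D-(−)-tartrate should give the (2R,3R)-trans-epoxide, which fixes C6 and the configuration at C7 that is inverted later.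

Step 4
Reactants: 5 [(2R,3R)-3-{2-[(tert-butyldimethylsilyl)oxy]ethyl}oxiran-2-yl]methanol
Product: 6 (2S,3R)-3-{2-[(tert-butyldimethylsilyl)oxy]ethyl}oxirane-2-carbaldehyde
Conditions: Dess–Martin periodinane, pyridine, CH2Cl2, 0 °C → rt
Reagents that add atoms: none
Why: Buffered Dess–Martin oxidation should give the epoxy aldehyde without epoxide opening or epimerisation (the CIP descriptor at C2 changes by priority only).

Step 5
Reactants: 1 3-[(tert-butyldimethylsilyl)oxy]propanal; 7 ethyltriphenylphosphonium iodide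
Product: 9 (Z)-tert-butyl[(4-iodopent-3-en-1-yl)oxy]dimethylsilane, via α-iodoethylidene ylide 8 (not isolated)
Conditions: 7, n-BuLi, THF, −78 °C → rt; I2, −78 °C; NaHMDS, −20 °C; then 1, −78 °C → rt
Reagents that add atoms: iodine, II
Why: Stork–Zhao-type Wittig olefination with the α-iodo ylide should give the (Z)-2-iodoalkene (iodine cis to the chain), the geometry later carried into C1=C10.

Step 6
Reactants: 9 (Z)-tert-butyl[(4-iodopent-3-en-1-yl)oxy]dimethylsilane
Product: 10 (Z)-4-iodopent-3-en-1-ol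
Conditions: TBAF, THF, 0 °C → rt
Reagents that add atoms: none
Why: Fluoride-mediated desilylation should free the primary alcohol and leave the vinyl iodide untouched.

Step 7
Reactants: 10 (Z)-4-iodopent-3-en-1-ol
Product: 11 (Z)-2,5-diiodopent-2-ene
Conditions: I2, PPh3, imidazole, CH2Cl2, 0 °C → rt
Reagents that add atoms: iodine, II
Why: Appel-type iodination should convert the primary alcohol into the iodide by SN2 displacement without touching the alkenyl iodide.

Step 8
Reactants: 11 (Z)-2,5-diiodopent-2-ene; 12 methyl bis(2,2,2-trifluoroethyl)phosphonoacetate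
Product: 13 methyl (Z)-2-[bis(2,2,2-trifluoroethoxy)phosphoryl]-6-iodohept-5-enoate (racemic at C2)
Conditions: 12, NaH, DMF, 0 °C; then 11, rt → 50 °C
Reagents that add atoms: none
Why: C-alkylation of the weakly basic phosphonoacetate anion with a primary iodide (SN2) should outrun elimination and give the α-substituted Still–Gennari reagent.

Step 9
Reactants: 6 (2S,3R)-3-{2-[(tert-butyldimethylsilyl)oxy]ethyl}oxirane-2-carbaldehyde; 13 methyl (Z)-2-[bis(2,2,2-trifluoroethoxy)phosphoryl]-6-iodohept-5-enoate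
Product: 14 methyl (2Z,5Z)-2-({(2R,3R)-3-[2-(tert-butyldimethylsilyloxy)ethyl]oxiran-2-yl}methylidene)-6-iodohept-5-enoate
Conditions: 13, KHMDS, 18-crown-6, THF, −78 °C; then 6, −78 °C
Reagents that add atoms: none
Why: Still–Gennari olefination of an α-oxygenated aldehyde should give the (Z)-trisubstituted enoate, which places C15 cis to C6 as the C4=C5 bond requires.

Step 10
Reactants: 14 methyl (2Z,5Z)-2-({(2R,3R)-3-[2-(tert-butyldimethylsilyloxy)ethyl]oxiran-2-yl}methylidene)-6-iodohept-5-enoate
Product: 15 (2Z,5Z)-2-({(2R,3R)-3-[2-(tert-butyldimethylsilyloxy)ethyl]oxiran-2-yl}methylidene)-6-iodohept-5-en-1-ol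
Conditions: DIBAL-H (2.5 equiv), CH2Cl2, −78 °C; Rochelle salt
Reagents that add atoms: none
Why: DIBAL-H reduction of a γ,δ-epoxy enoate at −78 °C should give the allylic alcohol (C15) faster than any hydride opening of the vinyl epoxide.

Step 11
Reactants: 15 (2Z,5Z)-2-({(2R,3R)-3-[2-(tert-butyldimethylsilyloxy)ethyl]oxiran-2-yl}methylidene)-6-iodohept-5-en-1-ol
Product: 16 (2Z,5Z)-2-({(2R,3R)-3-[2-(tert-butyldimethylsilyloxy)ethyl]oxiran-2-yl}methylidene)-6-iodohept-5-en-1-yl 3-methylbutanoate
Conditions: isovaleryl chloride, pyridine, DMAP (cat.), CH2Cl2, 0 °C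
Reagents that add atoms: 3-methylbutanoyl chloride, CC(C)CC(=O)Cl
Why: Base-buffered acylation of the primary allylic alcohol installs the C15 isovalerate before any other hydroxyl is free.

Step 12
Reactants: 16 (2Z,5Z)-2-({(2R,3R)-3-[2-(tert-butyldimethylsilyloxy)ethyl]oxiran-2-yl}methylidene)-6-iodohept-5-en-1-yl 3-methylbutanoate
Product: 17 (2Z,5Z)-2-{[(2R,3R)-3-(2-hydroxyethyl)oxiran-2-yl]methylidene}-6-iodohept-5-en-1-yl 3-methylbutanoate
Conditions: TBAF, AcOH, THF, 0 °C → rt
Reagents that add atoms: none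
Why: Acetic acid-buffered fluoride desilylation should free O9 without ester cleavage or acid-promoted opening of the vinyl epoxide.

Step 13
Reactants: 17 (2Z,5Z)-2-{[(2R,3R)-3-(2-hydroxyethyl)oxiran-2-yl]methylidene}-6-iodohept-5-en-1-yl 3-methylbutanoate; 18 2-(diethoxyphosphoryl)acetic acid
Product: 19 2-[(2R,3R)-3-{(1Z,5Z)-6-iodo-2-[(3-methylbutanoyloxy)methyl]hepta-1,5-dien-1-yl}oxiran-2-yl]ethyl 2-(diethoxyphosphoryl)acetate
Conditions: 18, EDC·HCl, DMAP (cat.), CH2Cl2, 0 °C → rt
Reagents that add atoms: none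
Why: Carbodiimide (Steglich-type) esterification attaches the nucleophilic C11–C12 unit to O9 under neutral conditions that the epoxide tolerates.

Step 14
Reactants: 19 2-[(2R,3R)-3-{(1Z,5Z)-6-iodo-2-[(3-methylbutanoyloxy)methyl]hepta-1,5-dien-1-yl}oxiran-2-yl]ethyl 2-(diethoxyphosphoryl)acetate
Product: 22 (4R,5R)-4-(2-hydroxyethyl)-5-{(1Z,5Z)-6-iodo-2-[(3-methylbutanoyloxy)methyl]hepta-1,5-dien-1-yl}-3-methylideneoxolan-2-one, via δ-lactone alkoxide 20 (not isolated), via phosphonolactone carbanion 21 (not isolated)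
Conditions: NaH (1.05 equiv), THF (0.02 M), 0 → 45 °C; then (CH2O)n, 0 °C → rt; aq. NH4Cl
Reagents that add atoms: formaldehyde (as paraformaldehyde), C=O
Why: Proposed new method: the phosphonoacetate carbanion should open the trans-epoxide at C7 by backside (SN2) attack in a 6-exo-tet closure, giving a δ-lactone and the C6 alkoxide; this alkoxide should add to the lactone carbonyl through a five-membered (5-exo-trig) transition state and expel the primary O9 alkoxide, contracting the δ-lactone to the γ-lactone, whose phosphonate carbanion then olefinates formaldehyde (Horner–Wadsworth–Emmons) to the exocyclic methylene. The closest known reactions are Stork-type epoxide-opening cyclisations of stabilised carbanions and the intermolecular phosphonoacetate/epoxide route to α-phosphono-γ-lactones followed by HWE methylenation; the new elements are the ester tether through O9 and the acyl shift. The only new stereocentre, C7, is set stereospecifically by inversion at the (3R)-epoxide carbon, which with retention at C6 converts the trans-epoxide into the cis-fused (6R,7R) lactone. The step needs attack at C7 rather than at the allylic C6, which the tether length should secure (six-membered exo versus seven-membered endo closure), and acyl transfer rather than alkoxide attack at phosphorus or at the isovalerate, which the nearby activated lactone carbonyl and the moderate temperature should secure.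

Step 15
Reactants: 22 (4R,5R)-4-(2-hydroxyethyl)-5-{(1Z,5Z)-6-iodo-2-[(3-methylbutanoyloxy)methyl]hepta-1,5-dien-1-yl}-3-methylideneoxolan-2-one
Product: 23 2-[(2R,3R)-2-{(1Z,5Z)-6-iodo-2-[(3-methylbutanoyloxy)methyl]hepta-1,5-dien-1-yl}-4-methylidene-5-oxooxolan-3-yl]acetaldehyde
Conditions: Dess–Martin periodinane, CH2Cl2, 0 °C → rt
Reagents that add atoms: none
Why: Dess–Martin oxidation should convert the primary alcohol into the C9 aldehyde without affecting the methylene lactone, the esters or the vinyl iodide.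

Step 16
Reactants: 23 2-[(2R,3R)-2-{(1Z,5Z)-6-iodo-2-[(3-methylbutanoyloxy)methyl]hepta-1,5-dien-1-yl}-4-methylidene-5-oxooxolan-3-yl]acetaldehyde
Product: 24 (6R,7R)-9-hydroxy-15-(3-methylbutanoyloxy)germacra-1(10)Z,4Z,11(13)-trien-12,6-olide as a mixture of C9 epimers
Conditions: CrCl2 (excess), NiCl2 (cat.), DMSO/THF, rt, high dilution (slow addition)
Reagents that add atoms: none
Why: Intramolecular Nozaki–Hiyama–Kishi addition of the (Z)-alkenylchromium to the aldehyde should close the ten-membered ring with retention of the C1=C10 geometry and with tolerance of the lactone and esters; the C9 configuration is left open here and set in steps 17–18.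

Step 17
Reactants: 24 (6R,7R)-9-hydroxy-15-(3-methylbutanoyloxy)germacra-1(10)Z,4Z,11(13)-trien-12,6-olide (C9 epimers)
Product: 25 (6R,7R)-15-(3-methylbutanoyloxy)-9-oxogermacra-1(10)Z,4Z,11(13)-trien-12,6-olide
Conditions: Dess–Martin periodinane, CH2Cl2, 0 °C
Reagents that add atoms: none
Why: Dess–Martin oxidation of the allylic alcohol should funnel both C9 epimers into one enone.

Step 18
Reactants: 25 (6R,7R)-15-(3-methylbutanoyloxy)-9-oxogermacra-1(10)Z,4Z,11(13)-trien-12,6-olide
Product: 26 (6R,7R,9S)-9-hydroxy-15-(3-methylbutanoyloxy)germacra-1(10)Z,4Z,11(13)-trien-12,6-olide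
Conditions: (R)-2-methyl-CBS-oxazaborolidine (cat.), catecholborane, toluene, −78 °C; MeOH, pH 7 buffer
Reagents that add atoms: none
Why: Corey–Bakshi–Shibata reduction with the alkenyl group (C10=C1) as the large substituent should deliver hydride from the (R)-catalyst to the Re face and give the (9S)-allylic alcohol by reagent control, while catecholborane at −78 °C should spare the methylene lactone and the esters.

Step 19
Reactants: 26 (6R,7R,9S)-9-hydroxy-15-(3-methylbutanoyloxy)germacra-1(10)Z,4Z,11(13)-trien-12,6-olide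
Product: 27 (6R,7R,9S)-9-acetoxy-15-(3-methylbutanoyloxy)germacra-1(10)Z,4Z,11(13)-trien-12,6-olide (target)
Conditions: Ac2O, pyridine, DMAP (cat.), CH2Cl2, 0 °C → rt
Reagents that add atoms: acetic anhydride, CC(=O)OC(C)=O
Why: DMAP-catalysed acetylation of the secondary allylic alcohol proceeds with retention and completes the target.

**Compound list**

1 | 3-[(tert-butyldimethylsilyl)oxy]propanal | CC(C)(C)[Si](C)(C)OCCC=O | starting material
2 | ethyl (triphenylphosphoranylidene)acetate | CCOC(=O)C=P(c1ccccc1)(c1ccccc1)c1ccccc1 | starting material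
3 | ethyl (E)-5-[(tert-butyldimethylsilyl)oxy]pent-2-enoate | CCOC(=O)/C=C/CCO[Si](C)(C)C(C)(C)C | intermediate
4 | (E)-5-[(tert-butyldimethylsilyl)oxy]pent-2-en-1-ol | OC/C=C/CCO[Si](C)(C)C(C)(C)C | intermediate
5 | [(2R,3R)-3-{2-[(tert-butyldimethylsilyl)oxy]ethyl}oxiran-2-yl]methanol | CC(C)(C)[Si](C)(C)OCC[C@H]1O[C@@H]1CO | intermediate
6 | (2S,3R)-3-{2-[(tert-butyldimethylsilyl)oxy]ethyl}oxirane-2-carbaldehyde | CC(C)(C)[Si](C)(C)OCC[C@H]1O[C@@H]1C=O | intermediate
7 | ethyltriphenylphosphonium iodide | CC[P+](c1ccccc1)(c1ccccc1)c1ccccc1.[I-] | starting material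
8 | (1-iodoethylidene)triphenylphosphorane (formed in the flask) | CC(I)=P(c1ccccc1)(c1ccccc1)c1ccccc1 | intermediate
9 | (Z)-tert-butyl[(4-iodopent-3-en-1-yl)oxy]dimethylsilane | CC(C)(C)[Si](C)(C)OCC/C=C(/C)I | intermediate
10 | (Z)-4-iodopent-3-en-1-ol | OCC/C=C(/C)I | intermediate
11 | (Z)-2,5-diiodopent-2-ene | ICC/C=C(/C)I | intermediate
12 | methyl bis(2,2,2-trifluoroethyl)phosphonoacetate | COC(=O)CP(=O)(OCC(F)(F)F)OCC(F)(F)F | starting material
13 | methyl (Z)-2-[bis(2,2,2-trifluoroethoxy)phosphoryl]-6-iodohept-5-enoate (racemic at C2) | COC(=O)C(CC/C=C(/C)I)P(=O)(OCC(F)(F)F)OCC(F)(F)F | intermediate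
14 | methyl (2Z,5Z)-2-({(2R,3R)-3-[2-(tert-butyldimethylsilyloxy)ethyl]oxiran-2-yl}methylidene)-6-iodohept-5-enoate | CC(C)(C)[Si](C)(C)OCC[C@H]1O[C@@H]1/C=C(\C(=O)OC)CC/C=C(/C)I | intermediate
15 | (2Z,5Z)-2-({(2R,3R)-3-[2-(tert-butyldimethylsilyloxy)ethyl]oxiran-2-yl}methylidene)-6-iodohept-5-en-1-ol | CC(C)(C)[Si](C)(C)OCC[C@H]1O[C@@H]1/C=C(\CO)CC/C=C(/C)I | intermediate
16 | 3-methylbutanoate of 15 | CC(C)(C)[Si](C)(C)OCC[C@H]1O[C@@H]1/C=C(\COC(=O)CC(C)C)CC/C=C(/C)I | intermediate
17 | (2Z,5Z)-2-{[(2R,3R)-3-(2-hydroxyethyl)oxiran-2-yl]methylidene}-6-iodohept-5-en-1-yl 3-methylbutanoate | OCC[C@H]1O[C@@H]1/C=C(\COC(=O)CC(C)C)CC/C=C(/C)I | intermediate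
18 | 2-(diethoxyphosphoryl)acetic acid | CCOP(=O)(OCC)CC(=O)O | starting material
19 | O9 diethylphosphonoacetate of 17 (trans-6,7-epoxide, 2R,3R) | CCOP(=O)(OCC)CC(=O)OCC[C@H]1O[C@@H]1/C=C(\COC(=O)CC(C)C)CC/C=C(/C)I | intermediate
20 | sodium alkoxide of the 3-(diethoxyphosphoryl)oxan-2-one formed by C11–C7 closure (C6 alkoxide; C6 and C7 as in 22; C11 epimers) | CCOP(=O)(OCC)C1C(=O)OCC[C@H]1[C@H]([O-])/C=C(\COC(=O)CC(C)C)CC/C=C(/C)I.[Na+] | intermediate
21 | sodium salt of the α-(diethoxyphosphoryl)-γ-lactone carbanion with free O9–H (C6 and C7 as in 22) | CCOP(=O)(OCC)[C-]1C(=O)O[C@H](/C=C(\COC(=O)CC(C)C)CC/C=C(/C)I)[C@@H]1CCO.[Na+] | intermediate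
22 | (4R,5R)-4-(2-hydroxyethyl)-5-{(1Z,5Z)-6-iodo-2-[(3-methylbutanoyloxy)methyl]hepta-1,5-dien-1-yl}-3-methylideneoxolan-2-one | C=C1C(=O)O[C@H](/C=C(\COC(=O)CC(C)C)CC/C=C(/C)I)[C@@H]1CCO | intermediate
23 | C9 aldehyde of 22 | C=C1C(=O)O[C@H](/C=C(\COC(=O)CC(C)C)CC/C=C(/C)I)[C@@H]1CC=O | intermediate
24 | (6R,7R)-9-hydroxy-15-(3-methylbutanoyloxy)germacra-1(10)Z,4Z,11(13)-trien-12,6-olide, C9 epimer mixture | C=C1C(=O)O[C@@H]2/C=C(\COC(=O)CC(C)C)CC/C=C(/C)C(O)C[C@H]12 | intermediate
25 | (6R,7R)-15-(3-methylbutanoyloxy)-9-oxogermacra-1(10)Z,4Z,11(13)-trien-12,6-olide | C=C1C(=O)O[C@@H]2/C=C(\COC(=O)CC(C)C)CC/C=C(/C)C(=O)C[C@H]12 | intermediate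
26 | (6R,7R,9S)-9-hydroxy-15-(3-methylbutanoyloxy)germacra-1(10)Z,4Z,11(13)-trien-12,6-olide | C=C1C(=O)O[C@@H]2/C=C(\COC(=O)CC(C)C)CC/C=C(/C)[C@@H](O)C[C@H]12 | intermediate
27 | (6R,7R,9S)-9-acetoxy-15-(3-methylbutanoyloxy)germacra-1(10)Z,4Z,11(13)-trien-12,6-olide | C=C1C(=O)O[C@@H]2/C=C(\COC(=O)CC(C)C)CC/C=C(/C)[C@@H](OC(C)=O)C[C@H]12 | target

**Step count**
Total steps: 19. Longest linear sequence: 15 steps (steps 1–4, then 9–19).

**Steps most likely to fail**

1. Step 14 (proposed new method). The tethered carbanion may open the epoxide at the allylic C6 or alkylate on oxygen. The C6 alkoxide may also attack phosphorus (the cyclopropane-forming Wadsworth–Emmons pathway) or the isovalerate instead of the lactone carbonyl.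
Fallback with known chemistry, untethered, from 5 back to 22. Epoxy alcohol 5 would be opened at C3 with inversion by diethyl[(trimethylsilyl)ethynyl]aluminium (known C3-selective alane opening of 2,3-epoxy alcohols) to give (2S,3R)-5-[(tert-butyldimethylsilyl)oxy]-3-[(trimethylsilyl)ethynyl]pentane-1,2-diol F1. Bis-silylation (TESOTf, 2,6-lutidine) would give the bis(triethylsilyl) ether F2, and Swern oxidation, which converts primary TES ethers directly, would give the α-silyloxy aldehyde F3. Still–Gennari olefination with 13 would give the (Z)-enoate F4, DIBAL-H the allylic alcohol F5, and isovaleryl chloride the ester F6. Buffered TBAF would remove the TES, TBS and C-silyl groups to give the alkynyl diol F7. Palladium(II)-catalysed cyclocarbonylation of the homopropargylic alcohol (Norton conditions: PdCl2, thiourea, CO) should then close the five-membered α-methylene lactone in preference to the six-membered one through O9 and give 22. Palladium stays in the +2 state in this cycle, so the vinyl iodide should survive.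

2. Step 16. Ring closure to the strained ten-membered ring may lose out to oligomerisation, and low-valent nickel may ionise the allylic lactone.
Fallback from 23 back to 25, closing the same bond as a ketone by an intramolecular acyl-Stille coupling. Pinnick oxidation of 23 would give the iodo acid F8. Pd(PPh3)4 and hexamethylditin would give the (Z)-alkenylstannane acid F9. Ghosez's chloroenamine would give the acid chloride F10 under neutral conditions. Palladium-catalysed Stille ketone synthesis at high dilution should then give enone 25 directly, which also removes step 17.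

3. Step 18. The reagent may be mismatched with the conformation of the macrocyclic (Z)-enone, giving poor facial selectivity, or the exocyclic methylene may be reduced in conjugate fashion.
Fallback from 25 back to 27 under substrate control. Luche reduction (NaBH4, CeCl3, MeOH, −78 °C) would be used instead. Any (9S)-alcohol obtained is 26 and is acetylated as in step 19. If the (9R)-alcohol F11 predominates, a Mitsunobu reaction with acetic acid (PPh3, DIAD) should give 27 with inversion at C9.

**Further compounds**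

F1 | step 14 | (2S,3R)-5-[(tert-butyldimethylsilyl)oxy]-3-[(trimethylsilyl)ethynyl]pentane-1,2-diol | C[Si](C)(C)C#C[C@@H](CCO[Si](C)(C)C(C)(C)C)[C@H](O)CO
F2 | step 14 | 1,2-bis(triethylsilyl) ether of F1 | C[Si](C)(C)C#C[C@@H](CCO[Si](C)(C)C(C)(C)C)[C@H](O[Si](CC)(CC)CC)CO[Si](CC)(CC)CC
F3 | step 14 | 2-(triethylsilyloxy) aldehyde from F2 (C5 aldehyde) | C[Si](C)(C)C#C[C@@H](CCO[Si](C)(C)C(C)(C)C)[C@H](O[Si](CC)(CC)CC)C=O
F4 | step 14 | (Z)-enoate from F3 and 13 | C[Si](C)(C)C#C[C@@H](CCO[Si](C)(C)C(C)(C)C)[C@H](O[Si](CC)(CC)CC)/C=C(\C(=O)OC)CC/C=C(/C)I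
F5 | step 14 | allylic alcohol from F4 | C[Si](C)(C)C#C[C@@H](CCO[Si](C)(C)C(C)(C)C)[C@H](O[Si](CC)(CC)CC)/C=C(\CO)CC/C=C(/C)I
F6 | step 14 | 3-methylbutanoate of F5 | C[Si](C)(C)C#C[C@@H](CCO[Si](C)(C)C(C)(C)C)[C@H](O[Si](CC)(CC)CC)/C=C(\COC(=O)CC(C)C)CC/C=C(/C)I
F7 | step 14 | desilylated alkynyl diol (free O6–H, O9–H, terminal alkyne) | C#C[C@@H](CCO)[C@H](O)/C=C(\COC(=O)CC(C)C)CC/C=C(/C)I
F8 | step 16 | C9 carboxylic acid from 23 | C=C1C(=O)O[C@H](/C=C(\COC(=O)CC(C)C)CC/C=C(/C)I)[C@@H]1CC(=O)O
F9 | step 16 | (Z)-trimethylstannyl alkene acid | C=C1C(=O)O[C@H](/C=C(\COC(=O)CC(C)C)CC/C=C(/C)[Sn](C)(C)C)[C@@H]1CC(=O)O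
F10 | step 16 | acid chloride of F9 | C=C1C(=O)O[C@H](/C=C(\COC(=O)CC(C)C)CC/C=C(/C)[Sn](C)(C)C)[C@@H]1CC(=O)Cl
F11 | step 18 | (6R,7R,9R)-9-hydroxy epimer of 26 | C=C1C(=O)O[C@@H]2/C=C(\COC(=O)CC(C)C)CC/C=C(/C)[C@H](O)C[C@H]12
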